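If the starting material charged to the larch flask is booked mole by mole, the books have few entries, and each remedy can be judged by the entry it touches.

| setting | larch | birch | flask |
|---|---|---|---|
| starting material | 20 mM | 20 mM | 20 mM |
| protic impurity | 6 mM | 6 mM | 6.00 mM |
| free catalyst | 6.4 mol% | 6.4 mol% | 6.4 mol% |
| temperature | 25 °C | 20 °C | 25 °C |
| remark | the very flask that is asked about, followed so far | run made earlier |  |
| time |  |  | 5.0 min |

- larch (time / min: product / %, starting material / %): 0.333: 21.1, 67.5; 1.00: 49.2, 30.0; 2.00: 65.2, 12.9; 2.50: 68.3, 9.8; 4.00: 72.8, 2.6; 5.00: 71.5, 1.7
- birch (time / min: product / %, starting material / %): 0.333: 15.6, 73.4; 1.00: 39.6, 42.1; 2.00: 58.2, 21.2; 2.50: 62.0, 13.2; 4.00: 69.6, 5.6; 5.00: 73.1, 4.0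

(readings scatter by 1 percentage point)

- Wednesday's: change nothing and wait 1.5 min more
- Monday's: at 5.0 min add free catalyst, 50.0 % of the amount charged, then wait 1.5 min
- Sunday's: at 5.0 min raise the temperature by 20 K, then wait 1.5 min
- Thursday's: at 5.0 min take out 90 % of the product then present, then wait 1.5 min

- product taken out counts as made
- steps under discussion: catalyst intermediate <-> free catalyst + product; starting material + free catalyst <-> catalyst intermediate; starting material + protic impurity -> quenched substrate
- additions bring no volume worth counting

1. product, in percent of the starting material first charged, at 5.0 min
2. the remedy with the largest gain of product, or "none" below 2 percentage points (Wednesday's / Monday's / Sunday's / Thursday's / none)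
3. product present, with what was taken out counted in, in percent of the starting material first charged, after Wednesday's
4. product present, with what was taken out counted in, in percent of the starting material first charged, after Sunday's

At 5.00 min the larch flask shows 1.7 % starting material and 71.5 % product, so 26.8 % of the charge stands in neither column. That entry can be booked to quenched substrate, since the protic impurity can take 30.0 % of the charge, and catalyst intermediate can hold up to 6.4 mol%. The quench carries a single arrow, so what is booked there does not return. Both catalytic steps carry double arrows, so starting material and product form one pool of 73.2 %.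

The larch readings give [product]/[starting material] = 42.1 at 5.00 min. This is taken as the stopping ratio, the value of [product]/[starting material] at which the catalysed conversion stands still in both directions, that is, its equilibrium constant. It is a rough reading, with 1 percentage point of scatter on so small a column.

The reckoning here freezes this ratio. In that reckoning, waiting and added catalyst both leave the pool divided as it stands, and free catalyst stands on both sides of the net conversion. The birch readings still climb, from 12.4 at 4.00 min to 18.3 at 5.00 min, so they give no stopping ratio at a second temperature, and this reckoning books no gain for Sunday's. Thursday's leaves 7.15 % product beside the starting material, and the small pool divides anew. That reckons to a gain of 1.5 points, less than the 2 points required. This reckoning therefore says none.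

The forecast differs. It gives 72.5 %, 73.4 % after Wednesday's and 74 % after Sunday's, and it names Thursday's at 3 to 4 points, on the ground that “Removing product releases the bound intermediate as product”.

The larch flask stands at 73.3 %. The gains are 0.13 points for Wednesday's, 0.12 points for Monday's, −5.2 points for Sunday's and 1.4 points for Thursday's, so the answer is none, with 73.4 % after Wednesday's and 68.1 % after Sunday's.

    catalyst intermediate ⇌ free catalyst + product (K = 2.00 M, k = 2.50 s⁻¹, Ea = 63.0 kJ mol⁻¹, ΔH = −63.0 kJ mol⁻¹)
    starting material + free catalyst ⇌ catalyst intermediate (K = 20.0 M⁻¹, k = 15.0 M⁻¹ s⁻¹, Ea = 38.0 kJ mol⁻¹, ΔH = 13.0 kJ mol⁻¹)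
    starting material + protic impurity → quenched substrate (k = 1.50 M⁻¹ s⁻¹, Ea = 36.0 kJ mol⁻¹)
    (constants at 25 °C)

In the larch flask at 5.0 min, the backward rate of catalyst intermediate to free catalyst + product is 95.7 % of its forward rate. The larch flask's [product]/[starting material] is 33.6 at 5.00 min and 41.2 at 50.0 min, where product has sunk to 69.7 %. The neighbour flask charged with 10 mM protic impurity holds 60.7 % product at a ratio of 41.4 at 5.0 min, and the stopping ratio of 42.1 divides its pool of 62.2 % into 60.8 % product.

The readings were computed on assumed constants; noise was put on by code.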